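Readings and results are calculated on assumed constants.

The closed, stirred flask holds the same substrate and reagent charges in each recipe, so the question is how much target survives at each temperature.

| flask | substrate | reagent | catalyst | temperature | remark | time |
|---|---|---|---|---|---|---|
| summer | 0.25 M | 0.45 M | 0.17 mM | 55 °C | run made earlier |  |
| spring | 0.25 M | 0.45 M | 0.38 mM | 90 °C | run made earlier |  |
| Saturday's | 0.25 M | 0.450 M | 0.25 mM | 80 °C |  | 6.0 d |
| Sunday's | 0.25 M | 0.450 M | 0.25 mM | 120 °C |  | 6.0 d |
| Tuesday's | 0.25 M | 0.450 M | 0.25 mM | 100 °C |  | 6.0 d |
| Wednesday's | 0.25 M | 0.450 M | 0.25 mM | 60 °C |  | 6.0 d |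

| run | time / d | target / % | substrate / % |
|---|---|---|---|
| summer | 3.00 | 29.0 | 69.6 |
| summer | 8.00 | 55.0 | 42.5 |
| summer | 15.0 | 71.7 | 23.6 |
| summer | 30.0 | 85.3 | 8.1 |
| spring | 1.04 | 73.9 | 17.1 |
| spring | 2.50 | 84.3 | 1.9 |
| spring | 3.00 | 84.3 | 2.1 |
| spring | 5.00 | 85.8 | 1.0 |

(readings scatter by 0.5 percentage points)

1. the flask with the highest amount of target, in percent of the substrate charged ("all alike" if they lie within 1.5 percentage points) (Saturday's / Sunday's / Tuesday's / Wednesday's / all alike)
2. final target, as a percentage of the substrate charged, in Saturday's
3. final target, as a percentage of the substrate charged, in Sunday's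
4. final target, as a percentage of the substrate charged, in Tuesday's
5. final target, as a percentage of the substrate charged, in Wednesday's

On your hunch that the hottest flask wins by finishing first, the readings point the other way. Call the gap the charge found neither as substrate nor as target. In the summer run the gap grows from 4.61% of the converted substrate at 3.00 d to 7.18% at 30.0 d. In the spring run the gap reads 13.3% of the converted substrate at 5.00 d. My reading is that a substrate and a target destroy each other.

The loss number s is then the rate of that loss over the rate of making target, with target at the whole charge. With converted share X, target share Y and mean target Y/2, Y/X = (1 − sY/2)/(1 + sY/2). The last readings give 0.0873 for summer and 0.167 for spring. Taking s as inverse to the catalyst charge, these give the loss step an activation energy above that of the making step by 41.0 kJ mol⁻¹.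

So Sunday's loss number is 0.714. With X and Y at the whole charge on the right, Y comes to 47.4%. Put back, that gives 71.1%, and the rounds close in on an end estimate of 63.2%. Tuesday's loss number 0.364 gives 75.8%, and Saturday's 0.172 gives 86.2%, the highest of the three.

The forecast names Saturday's, with 85% there, 77% in Sunday's, 83% in Tuesday's and 66% in Wednesday's, noting that “selectivity falls with temperature”. My end estimates for Sunday's and Tuesday's stand lower than its figures.

The flasks give 83.0% in Saturday's, 61.3% in Sunday's, 74.2% in Tuesday's and 67.3% in Wednesday's, so Saturday's holds the most target.

    substrate + reagent + catalyst → catalyst + target (k = 5.30 M⁻² min⁻¹, Ea = 58.0 kJ mol⁻¹)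
    substrate + target → side product (k = 2.80 × 10⁻⁴ M⁻¹ min⁻¹, Ea = 99.0 kJ mol⁻¹)
    (constants at 80 °C)

Each percentage of side product counts as two, one substrate and one target. Sunday's has 0% substrate left at 6.00 d, and its 61.3% stands beside the end estimate of 63.2%. A neighbour of Sunday's with 0.150 mM of catalyst instead of 0.25 mM has the loss number 1.19, which gives an end estimate of 52.4%. That neighbour ends with 0% substrate, 49.8% side product and 50.2% target.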